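3 questions stood on this flask, and two of them hang on one number: the ratio of D to J late in the run.

| setting | Tuesday's | Monday's | flask |
|---|---|---|---|
| Z | 20 mM | 20 mM | 20 mM |
| G | 13 mM | 30 mM | 20.0 mM |
| remark | run made earlier | run made earlier |  |
| time |  |  | 12 h |

- Tuesday's (time / h: D / %, J / %): 1.00: 55, 6; 1.50: 57, 7; 2.50: 54, 5; 4.00: 56, 6; 8.00: 57, 7; 12.0: 56, 7
- Monday's (time / h: D / %, J / %): 0.833: 42, 7; 2.50: 46, 3; 4.00: 45, 5; 6.00: 43, 5; 10.0: 45, 5; 12.0: 46, 5

(each reading ± 1.5 percentage points)

- ratio of D to J at 4.0 min
- ratio of D to J at 12 h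
- which of D and J there is more of at 12 h

- percentages count the Z that a species holds: one Q counts as two
- solid, in amounts per volume of the solution: Z
- candidate steps: L <-> D; L <-> J; E + G -> X; Z <-> E; E + J -> Q; E -> L
- at the start none of Z is in solution

The candidate steps were these: Z dissolves to E, E gives L, L exchanges with D and with J, E + G gives X, and E + J gives Q.

I reckoned the ratio two ways, from the summed readings of each run. Tuesday's, with 13 mM of G, gave 8.82; Monday's, with 30 mM, gave 8.90. D read lower in Monday's run, 44.5 % on average against 55.8 % in Tuesday's, yet the ratio held. So I trusted their mean, the late split S, the D-to-J ratio read once both stand flat, 8.86. I read that flatness as thermodynamic rather than kinetic control, with J a small correction to D: J = D/S. For this flask I committed to S at 12 h, with D ahead.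

Monday's first reading came sooner than Tuesday's first, and I held S against it. At 0.833 h in Monday's run, S turns D of 42 % into J of 4.74 %, but J read 7 %, a miss of 2.3 percentage points against a scatter of 1.5 points. I took that for scatter. But 4.0 min lies earlier than any reading, and for that ratio I had no reckoning.

The forecast gave 4 at 4.0 min, 8.9 at 12 h, and D ahead, saying of the early ratio that “no reading is early enough to show the kinetic split from L”.

The flask gave 4.42 at 4.0 min, 9.06 at 12 h, and D ahead, so the forecast was right on each.

    L ⇌ D (K = 2.90, k = 1.30 min⁻¹)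
    L ⇌ J (K = 0.320, k = 2.20 min⁻¹)
    E + G → X (k = 2.20 L mol⁻¹ min⁻¹)
    Z ⇌ E, rate k4*(cs4 - [E]) while solid is left; crystals form when [E] > cs4 (solubility = 12.0 mM, k = 0.0520 min⁻¹)
    E + J → Q (k = 0.920 L mol⁻¹ min⁻¹)
    E → L (k = 0.110 min⁻¹)

At 12 h this flask held D at 50.6 %, and D/S gives J of 5.71 % against 5.58 % found; its ratio at 4.0 min had been about half of that late value. The neighbouring flask had Z cut to 8.0 mM, which put G at 2.50 equiv. Its ratio at 12 h was 9.06, and its D stood at 49.7 %, so D/S gives J of 5.61 %; its J stood at 5.48 %.

The earlier runs and the new flask come from a simulation on assumed constants; the scatter is artificial.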